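The carbocycle of the chromenone (C-4a, C-5, C-6, C-7, C-8, C-8a) is not taken from a phloroglucinol but grown from a four-membered ring. In a Danheiser benzannulation, 3-tert-butoxy-4-prenylcyclobutenone and an enantiopure ynol ether that already carries the lavandulyl-type side chain merge by 4π opening, [2+2] addition, 4π opening and 6π closure into a pentasubstituted phenol. The step exploits the alternation in that ring: oxygen on C-5, C-7 and C-8a, carbon on C-4a, C-6 and C-8. The oxygens arrive differentiated (OtBu, OEt, OH), the unactivated side chain sits on C-8, the prenyl group becomes the pyran. Acylation and a ligand-controlled dearomatising prenylation at C-8 finish the route.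

Key step: step 7

Remark: ring positions are given in the 2H-chromene numbering of the target (O-1, C-2, C-3, C-4, C-4a, C-5 to C-8, C-8a).
Assumption: step 10 is written for the ligand enantiomer that gives the 8R configuration.

Step 1
Reactants: 1 (S)-4-benzyl-1,3-oxazolidin-2-one; 2 3-methylbut-2-enoyl chloride
Product: 4 (S)-4-benzyl-3-(3-methylbut-2-enoyl)-1,3-oxazolidin-2-one, via lithium oxazolidinide 3 (not isolated)
Conditions: n-BuLi, THF, −78 °C; then 2, −78 → 0 °C
Reagents that add atoms: none
Why: N-acylation of the lithiated oxazolidinone by the acid chloride (attachment of the Evans auxiliary) should be fast at low temperature and creates no stereocentre.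

Step 2
Reactants: 4 (S)-4-benzyl-3-(3-methylbut-2-enoyl)-1,3-oxazolidin-2-one; 5 methyl (E)-4-bromo-2-methylbut-2-enoate
Product: 7 methyl (2E,5S)-5-{[(4S)-4-benzyl-2-oxo-1,3-oxazolidin-3-yl]carbonyl}-2,6-dimethylhepta-2,6-dienoate, via sodium dienolate 6 (not isolated)
Conditions: NaN(SiMe3)2, THF, −78 °C; then 5, −78 → −40 °C
Reagents that add atoms: none
Why: Evans alkylation in its deconjugative form: γ-deprotonation should give the chelated Z-dienolate 6, which the allylic bromide alkylates at the α-carbon (SN2) on the face opposite the benzyl group, setting C-5 as S and leaving the isopropenyl group.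

Step 3
Reactants: 7 methyl (2E,5S)-5-{[(4S)-4-benzyl-2-oxo-1,3-oxazolidin-3-yl]carbonyl}-2,6-dimethylhepta-2,6-dienoate
Product: 8 methyl (2E,5S)-5-(hydroxymethyl)-2,6-dimethylhepta-2,6-dienoate
Conditions: NaBH4, THF/H2O, 0 °C → rt
Reagents that add atoms: none
Why: Hydride reduction of the N-acyloxazolidinone (reductive auxiliary cleavage) should give the primary alcohol while the conjugated methyl ester is inert to NaBH4 in wet THF and the stereocentre is not enolised.

Step 4
Reactants: 8 methyl (2E,5S)-5-(hydroxymethyl)-2,6-dimethylhepta-2,6-dienoate; 9 ethoxyethyne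
Product: 12 methyl (2E,5R)-5-(3-ethoxyprop-2-yn-1-yl)-2,6-dimethylhepta-2,6-dienoate, via triflate 10 (not isolated), via lithium ethoxyacetylide 11 (not isolated)
Conditions: Tf2O, 2,6-lutidine, CH2Cl2, −78 °C; then 11 (from 9, n-BuLi, THF, −78 °C), DMPU, −78 → −30 °C
Reagents that add atoms: none
Why: SN2 alkylation of the lithium alkoxyacetylide by the primary triflate should outrun addition to the ester at low temperature and builds the later C-8–CH2 bond at the acyclic stage without touching the stereocentre (its descriptor becomes R by priority only).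

Step 5
Reactants: 13 trichloroethene; 14 potassium tert-butoxide
Product: 17 tert-butoxyethyne, via dichlorovinyl ether 15 (not isolated), via lithium tert-butoxyacetylide 16 (not isolated)
Conditions: THF, −78 °C → rt; then n-BuLi (2.2 equiv), −78 °C; then MeOH
Reagents that add atoms: none
Why: Addition–elimination of tert-butoxide on trichloroethene should give the dichlorovinyl ether, which n-BuLi converts by elimination and chlorine–lithium exchange into the lithium alkoxyacetylide (standard alkoxyalkyne synthesis), protonated by methanol.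

Step 6
Reactants: 18 5-methylhex-4-enoic acid; 17 tert-butoxyethyne
Product: 21 3-tert-butoxy-4-(3-methylbut-2-en-1-yl)cyclobut-2-en-1-one (racemic), via acid chloride 19 (not isolated), via prenylketene 20 (not isolated)
Conditions: (COCl)2, cat. DMF, CH2Cl2, 0 °C → rt; then 17, Et3N, CH2Cl2, rt
Reagents that add atoms: none
Why: Dehydrochlorination of the acid chloride should give aldoketene 20, which the electron-rich ynol ether traps in a regioselective [2+2] cycloaddition (ketene carbonyl carbon to the unsubstituted alkyne carbon); the stereocentre of the racemic cyclobutenone is erased in step 7.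

Step 7
Reactants: 21 3-tert-butoxy-4-(3-methylbut-2-en-1-yl)cyclobut-2-en-1-one; 12 methyl (2E,5R)-5-(3-ethoxyprop-2-yn-1-yl)-2,6-dimethylhepta-2,6-dienoate
Product: 26 methyl (2E,5R)-5-{[4-tert-butoxy-6-ethoxy-2-hydroxy-3-(3-methylbut-2-en-1-yl)phenyl]methyl}-2,6-dimethylhepta-2,6-dienoate, via vinylketene 22 (not isolated), via vinylcyclobutenone 23 (not isolated), via dienylketene 24 (not isolated), via cyclohexadienone 25 (not isolated)
Conditions: toluene, 80 °C, then 110 °C, sealed tube (21: 1.5 equiv)
Reagents that add atoms: none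
Why: Danheiser benzannulation: thermal 4π-electrocyclic opening of cyclobutenone 21 should give vinylketene 22, whose [2+2] cycloaddition with ynol ether 12 gives the four-membered vinylcyclobutenone 23; a second 4π opening gives dienylketene 24, and a thermal disrotatory 6π-electrocyclisation (bond between the ketene carbon and the alkene terminus) closes the six-membered ring 25, which tautomerises to phenol 26. The closest known reaction type is the benzannulation of 3-alkoxycyclobutenones with 1-alkoxyalkynes. The four-membered ring is formed by [2+2] cycloaddition and the six-membered ring by 6π-electrocyclic closure, so the carbocycle grows from four to six carbons by taking up the two alkyne carbons. No new stereocentre persists, because the sp3 carbons of 23 and 25 are erased by ring opening and tautomerisation, and the side-chain centre is a spectator. The step needs one regiochemistry in the [2+2] addition, which the polarisation of the ynol ether secures (its oxygen-free carbon attacks the ketene carbonyl carbon), so that OEt ends next to the side chain and the free OH between side chain and prenyl group. Holding 80 °C until 12 is consumed should keep it below the temperature of its retro-ene loss of ethylene.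

Step 8
Reactants: 26 methyl (2E,5R)-5-{[4-tert-butoxy-6-ethoxy-2-hydroxy-3-(3-methylbut-2-en-1-yl)phenyl]methyl}-2,6-dimethylhepta-2,6-dienoate
Product: 27 methyl (2E,5R)-5-[(5-tert-butoxy-7-ethoxy-2,2-dimethyl-2H-chromen-8-yl)methyl]-2,6-dimethylhepta-2,6-dienoate
Conditions: DDQ, benzene, rt → 60 °C
Reagents that add atoms: none
Why: Oxidative chromene cyclisation: DDQ should abstract hydride from the benzylic-allylic CH2 of the o-prenylphenol, and the o-quinone methide closes by oxa-6π-electrocyclisation onto the only free phenol oxygen, which fixes the pyran oxygen on C-8a.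

Step 9
Reactants: 27 methyl (2E,5R)-5-[(5-tert-butoxy-7-ethoxy-2,2-dimethyl-2H-chromen-8-yl)methyl]-2,6-dimethylhepta-2,6-dienoate; 28 (R)-2-methylbutanoic acid
Product: 31 methyl (2E,5R)-5-({7-ethoxy-5-hydroxy-2,2-dimethyl-6-[(2R)-2-methylbutanoyl]-2H-chromen-8-yl}methyl)-2,6-dimethylhepta-2,6-dienoate, via acid chloride 29 (not isolated), via aryloxytitanium trichloride 30 (not isolated)
Conditions: 28, (COCl)2, cat. DMF, CH2Cl2; 27, TiCl4, CH2Cl2, −78 °C; then 29, −78 → −30 °C; aq. NaHCO3
Reagents that add atoms: none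
Why: Lewis-acid-mediated ortho-acylation of a phenol (Friedel–Crafts type): TiCl4 should cleave the aryl tert-butyl ether to titanium phenoxide 30, which delivers the acid chloride to C-6, the only free ring carbon, while the chiral-pool 2-methylbutanoyl centre is not enolised at low temperature.

Step 10
Reactants: 31 methyl (2E,5R)-5-({7-ethoxy-5-hydroxy-2,2-dimethyl-6-[(2R)-2-methylbutanoyl]-2H-chromen-8-yl}methyl)-2,6-dimethylhepta-2,6-dienoate; 32 3-methylbut-2-en-1-yl acetate
Product: 33 methyl (2E,5R)-5-({(8R)-7-ethoxy-2,2-dimethyl-6-[(2R)-2-methylbutanoyl]-8-(3-methylbut-2-en-1-yl)-5-oxo-5,8-dihydro-2H-chromen-8-yl}methyl)-2,6-dimethylhepta-2,6-dienoate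
Conditions: Pd2(dba)3·CHCl3 (2.5 mol %), DACH-phenyl Trost ligand (7.5 mol %, the enantiomer that leads to the 8R product), Cs2CO3, toluene, 0 °C → rt
Reagents that add atoms: none
Why: Asymmetric Tsuji–Trost allylic alkylation with dearomatisation: the caesium phenoxide should attack the π-prenyl complex formed from zerovalent palladium with its para carbon C-8 (both ortho carbons are blocked) at the unsubstituted allyl terminus, and the chiral ligand selects the face of C-8, setting the quaternary centre as R independently of the remote side-chain centre.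

Step 11
Reactants: 33 methyl (2E,5R)-5-({(8R)-7-ethoxy-2,2-dimethyl-6-[(2R)-2-methylbutanoyl]-8-(3-methylbut-2-en-1-yl)-5-oxo-5,8-dihydro-2H-chromen-8-yl}methyl)-2,6-dimethylhepta-2,6-dienoate
Product: 34 (2E,5R)-5-({(8R)-7-hydroxy-2,2-dimethyl-6-[(2R)-2-methylbutanoyl]-8-(3-methylbut-2-en-1-yl)-5-oxo-5,8-dihydro-2H-chromen-8-yl}methyl)-2,6-dimethylhepta-2,6-dienoic acid (target)
Conditions: LiOH·H2O, THF/H2O, 40 °C; then 1 M HCl
Reagents that add atoms: lithium hydroxide (hydroxide oxygen), [Li+].[OH-]
Why: Saponification of the methyl ester and addition–elimination hydrolysis of the vinylogous ethyl ester (activated by two carbonyl groups) should give the acid and the enol, with no stereocentre touched because the triketone is held as its enolate and C-8 keeps two different ring neighbours.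

Compound list
1 | (S)-4-benzyl-1,3-oxazolidin-2-one | O=C1N[C@@H](Cc2ccccc2)CO1 | starting material
2 | 3-methylbut-2-enoyl chloride | CC(C)=CC(=O)Cl | starting material
3 | lithium (S)-4-benzyl-2-oxo-1,3-oxazolidin-3-ide | [Li+].O=C1[N-][C@@H](Cc2ccccc2)CO1 | intermediate
4 | (S)-4-benzyl-3-(3-methylbut-2-enoyl)-1,3-oxazolidin-2-one | CC(C)=CC(=O)N1[C@@H](Cc2ccccc2)COC1=O | intermediate
5 | methyl (E)-4-bromo-2-methylbut-2-enoate | COC(=O)/C(C)=C/CBr | starting material
6 | sodium (1Z)-1-[(4S)-4-benzyl-2-oxo-1,3-oxazolidin-3-yl]-3-methylbuta-1,3-dien-1-olate | [Na+].C=C(C)/C=C(\[O-])N1[C@@H](Cc2ccccc2)COC1=O | intermediate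
7 | methyl (2E,5S)-5-{[(4S)-4-benzyl-2-oxo-1,3-oxazolidin-3-yl]carbonyl}-2,6-dimethylhepta-2,6-dienoate | C=C(C)[C@H](C/C=C(\C)C(=O)OC)C(=O)N1[C@@H](Cc2ccccc2)COC1=O | intermediate
8 | methyl (2E,5S)-5-(hydroxymethyl)-2,6-dimethylhepta-2,6-dienoate | C=C(C)[C@H](C/C=C(\C)C(=O)OC)CO | intermediate
9 | ethoxyethyne | C#COCC | starting material
10 | methyl (2E,5S)-2,6-dimethyl-5-{[(trifluoromethanesulfonyl)oxy]methyl}hepta-2,6-dienoate | C=C(C)[C@H](C/C=C(\C)C(=O)OC)COS(=O)(=O)C(F)(F)F | intermediate
11 | lithium ethoxyacetylide | [Li+].[C-]#COCC | intermediate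
12 | methyl (2E,5R)-5-(3-ethoxyprop-2-yn-1-yl)-2,6-dimethylhepta-2,6-dienoate | C=C(C)[C@H](C/C=C(\C)C(=O)OC)CC#COCC | intermediate
13 | trichloroethene | ClC=C(Cl)Cl | starting material
14 | potassium tert-butoxide | [K+].CC(C)(C)[O-] | starting material
15 | (E)-1-tert-butoxy-1,2-dichloroethene | CC(C)(C)O/C(Cl)=C\Cl | intermediate
16 | lithium tert-butoxyacetylide | [Li+].[C-]#COC(C)(C)C | intermediate
17 | tert-butoxyethyne | C#COC(C)(C)C | intermediate
18 | 5-methylhex-4-enoic acid | CC(C)=CCCC(=O)O | starting material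
19 | 5-methylhex-4-enoyl chloride | CC(C)=CCCC(=O)Cl | intermediate
20 | (3-methylbut-2-en-1-yl)ketene (6-methylhepta-1,5-dien-1-one) | CC(C)=CCC=C=O | intermediate
21 | 3-tert-butoxy-4-(3-methylbut-2-en-1-yl)cyclobut-2-en-1-one, racemic | CC(C)=CCC1C(=O)C=C1OC(C)(C)C | intermediate
22 | (3Z)-3-tert-butoxy-7-methylocta-1,3,6-trien-1-one (vinylketene) | O=C=C/C(OC(C)(C)C)=C/CC=C(C)C | intermediate
23 | methyl (2E,5R)-5-({3-[(1Z)-1-tert-butoxy-5-methylhexa-1,4-dien-1-yl]-2-ethoxy-4-oxocyclobut-1-en-1-yl}methyl)-2,6-dimethylhepta-2,6-dienoate, both configurations at the ring CH | C=C(C)[C@H](C/C=C(\C)C(=O)OC)CC1=C(OCC)C(/C(OC(C)(C)C)=C/CC=C(C)C)C1=O | intermediate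
24 | methyl (2E,5R)-5-[(3E,5Z)-5-tert-butoxy-3-ethoxy-9-methyl-2-(oxomethylidene)deca-3,5,8-trien-1-yl]-2,6-dimethylhepta-2,6-dienoate (dienylketene) | C=C(C)[C@H](C/C=C(\C)C(=O)OC)CC(=C=O)/C(OCC)=C\C(OC(C)(C)C)=C\CC=C(C)C | intermediate
25 | methyl (2E,5R)-5-{[4-tert-butoxy-2-ethoxy-5-(3-methylbut-2-en-1-yl)-6-oxocyclohexa-1,3-dien-1-yl]methyl}-2,6-dimethylhepta-2,6-dienoate, both configurations at ring C-5 | C=C(C)[C@H](C/C=C(\C)C(=O)OC)CC1=C(OCC)C=C(OC(C)(C)C)C(CC=C(C)C)C1=O | intermediate
26 | methyl (2E,5R)-5-{[4-tert-butoxy-6-ethoxy-2-hydroxy-3-(3-methylbut-2-en-1-yl)phenyl]methyl}-2,6-dimethylhepta-2,6-dienoate | C=C(C)[C@H](C/C=C(\C)C(=O)OC)Cc1c(OCC)cc(OC(C)(C)C)c(CC=C(C)C)c1O | intermediate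
27 | methyl (2E,5R)-5-[(5-tert-butoxy-7-ethoxy-2,2-dimethyl-2H-chromen-8-yl)methyl]-2,6-dimethylhepta-2,6-dienoate | C=C(C)[C@H](C/C=C(\C)C(=O)OC)Cc1c(OCC)cc(OC(C)(C)C)c2C=CC(C)(C)Oc12 | intermediate
28 | (R)-2-methylbutanoic acid | CC[C@@H](C)C(=O)O | starting material
29 | (R)-2-methylbutanoyl chloride | CC[C@@H](C)C(=O)Cl | intermediate
30 | trichlorotitanium aryloxide of the 5-hydroxychromene (Ti–O on C-5 of 27 after loss of tert-butyl) | C=C(C)[C@H](C/C=C(\C)C(=O)OC)Cc1c(OCC)cc(O[Ti](Cl)(Cl)Cl)c2C=CC(C)(C)Oc12 | intermediate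
31 | methyl (2E,5R)-5-({7-ethoxy-5-hydroxy-2,2-dimethyl-6-[(2R)-2-methylbutanoyl]-2H-chromen-8-yl}methyl)-2,6-dimethylhepta-2,6-dienoate | C=C(C)[C@H](C/C=C(\C)C(=O)OC)Cc1c(OCC)c(C(=O)[C@H](C)CC)c(O)c2C=CC(C)(C)Oc12 | intermediate
32 | 3-methylbut-2-en-1-yl acetate (prenyl acetate) | CC(C)=CCOC(C)=O | starting material
33 | methyl (2E,5R)-5-({(8R)-7-ethoxy-2,2-dimethyl-6-[(2R)-2-methylbutanoyl]-8-(3-methylbut-2-en-1-yl)-5-oxo-5,8-dihydro-2H-chromen-8-yl}methyl)-2,6-dimethylhepta-2,6-dienoate | C=C(C)[C@H](C/C=C(\C)C(=O)OC)C[C@]1(CC=C(C)C)C(OCC)=C(C(=O)[C@H](C)CC)C(=O)C2=C1OC(C)(C)C=C2 | intermediate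
34 | (2E,5R)-5-({(8R)-7-hydroxy-2,2-dimethyl-6-[(2R)-2-methylbutanoyl]-8-(3-methylbut-2-en-1-yl)-5-oxo-5,8-dihydro-2H-chromen-8-yl}methyl)-2,6-dimethylhepta-2,6-dienoic acid | C=C(C)[C@H](C/C=C(\C)C(=O)O)C[C@]1(CC=C(C)C)C(O)=C(C(=O)[C@H](C)CC)C(=O)C2=C1OC(C)(C)C=C2 | target

Total step count: 11. Longest linear sequence: 9 steps (steps 1, 2, 3, 4, 7, 8, 9, 10, 11); steps 5 and 6 form the short side branch to cyclobutenone 21.

Steps most likely to fail

1. Step 10. The ligand may discriminate the two faces of C-8 poorly, because the reacting carbon is para to the metal-bound oxygen, or O-prenylation may not revert to C-alkylation. The fallback replaces π-allyl chemistry by asymmetric phase-transfer alkylation: it sets out from 31 and uses prenyl bromide, N-(9-anthracenylmethyl)cinchonidinium or -cinchoninium bromide (10 mol %, whichever gives the 8R configuration) and CsOH·H2O in toluene/CHCl3 at −40 °C, so that the chiral ammonium phenoxide ion pair shields one face of C-8 in an SN2 alkylation. Both pseudoenantiomeric salts are at hand. The fallback comes back to the route at 33 and forms no new compound.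

2. Step 9. Hydrochlorination or cationic oligomerisation of the chromene and isopropenyl double bonds may compete with acylation under TiCl4. The fallback puts the acyl group on before the pyran exists and without a Lewis acid. It sets out from phenol 26: esterification with acid chloride 29 (pyridine, DMAP, CH2Cl2) should give the aryl ester F1. Photo-Fries rearrangement (254 nm, cyclohexane) then moves the acyl group to the only free ring carbon, para to the oxygen, to give the acylphenol F2. DDQ closes the pyran as in step 8 to the acylchromene tert-butyl ether F3, which the acyl group deactivates towards acid. 85 % aqueous H3PO4 in toluene removes the tert-butyl group, and the route is rejoined at 31.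

3. Step 7. Ynol ether 12 may be lost by thermal retro-ene elimination of ethylene, or consumed by ketene intermediates, before the [2+2] addition, or the cascade may stall at the vinylcyclobutenone. The fallback divides the cascade and makes its first half photochemical. It sets out from 21 and 12: irradiation (Pyrex-filtered mercury lamp, benzene, room temperature) opens 21 to 22 without heat, 22 adds 12, and vinylcyclobutenone 23 is isolated. Compound 23 alone is then heated in toluene (80–110 °C) for the ring expansion, and the route is rejoined at 26. No new compound is formed.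

Further compounds
F0 | step 10 | none | none
F1 | step 9 | methyl (2E,5R)-5-{[4-tert-butoxy-6-ethoxy-2-{[(2R)-2-methylbutanoyl]oxy}-3-(3-methylbut-2-en-1-yl)phenyl]methyl}-2,6-dimethylhepta-2,6-dienoate | C=C(C)[C@H](C/C=C(\C)C(=O)OC)Cc1c(OCC)cc(OC(C)(C)C)c(CC=C(C)C)c1OC(=O)[C@H](C)CC
F2 | step 9 | methyl (2E,5R)-5-({4-tert-butoxy-6-ethoxy-2-hydroxy-5-[(2R)-2-methylbutanoyl]-3-(3-methylbut-2-en-1-yl)phenyl}methyl)-2,6-dimethylhepta-2,6-dienoate | C=C(C)[C@H](C/C=C(\C)C(=O)OC)Cc1c(OCC)c(C(=O)[C@H](C)CC)c(OC(C)(C)C)c(CC=C(C)C)c1O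
F3 | step 9 | methyl (2E,5R)-5-({5-tert-butoxy-7-ethoxy-2,2-dimethyl-6-[(2R)-2-methylbutanoyl]-2H-chromen-8-yl}methyl)-2,6-dimethylhepta-2,6-dienoate | C=C(C)[C@H](C/C=C(\C)C(=O)OC)Cc1c(OCC)c(C(=O)[C@H](C)CC)c(OC(C)(C)C)c2C=CC(C)(C)Oc12
F0 | step 7 | none | none
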